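**Retrosynthetic overview**

1. Feature: in ring A (the benzene ring with CH3 and CHO) the carbon that carries the depsidone lactone carbonyl lies between the C–CH3 carbon and the C–O(aryl) carbon and is para to the ring A phenol oxygen. A phenol iodinates at exactly this position, so the carbonyl carbon can be delivered there as CO instead of being carried as a di-ortho-substituted acid.
2. Key disconnection: the central seven-membered lactone (ring D; aryl–C(=O) and C(=O)–O bonds) by palladium-catalysed carbonylative lactonisation of an ortho-iodo diaryl ether phenol. The ether C–O bond comes from SNAr of a ring B phenol on a 2-fluoro-3-iodobenzaldehyde.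
3. Ring B with its fused lactol lactone (ring C, masked as the methyl pseudo-ester) comes from a Diels–Alder benzannulation of a 4-benzyloxy-1,3-bis(silyloxy)diene with methyl 4,4-diethoxybut-2-ynoate. The benzyl ether marks the oxygen that becomes the diaryl ether; THP ethers mask the other two and leave under acid too mild to touch the ring A MOM ether.
4. Endgame: boron-templated hydroxymethylation of ring B, acid unmasking, fumarate ester through the ortho-quinone methide, and the lactol stereocentre last by crystallisation of a cinchona alkaloid salt.
5. Ring order: rings B and C (step 7), ring A bought as a phenol, ring D (step 12).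

Key step: step 12

Assumption: the lactol carbon of the hydroxyphthalide epimerises in solution by ring–chain tautomerism, so it is carried racemic and fixed last; the alkaloid used is that whose salt with the (R) lactol is the less soluble one, which screening of both pseudo-enantiomers would have to settle.

**Route**

Step 1
Reactants: 1 3-fluoro-5-methylphenol
Product: 2 3-fluoro-4-iodo-5-methylphenol
Conditions: NIS (1.05 equiv), TsOH·H2O (0.1 equiv), MeCN, 0 °C → rt
Reagents that add atoms: N-iodosuccinimide, O=C1CCC(=O)N1I
Why: Electrophilic aromatic iodination of the phenol is expected para to the hydroxyl, at the carbon between the C–F and C–CH3 carbons, as in the para halogenation of 3,5-disubstituted phenols, and minor ortho isomers should be removed by crystallisation.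

Step 2
Reactants: 2 3-fluoro-4-iodo-5-methylphenol
Product: 3 1-fluoro-2-iodo-5-(methoxymethoxy)-3-methylbenzene
Conditions: MOMCl, i-Pr2NEt, CH2Cl2, 0 °C → rt
Reagents that add atoms: chloromethyl methyl ether, COCCl
Why: O-alkylation of the phenol with the reactive chloromethyl ether under amine base gives the MOM ether, which directs the next lithiation and survives base and weak acid.

Step 3
Reactants: 3 1-fluoro-2-iodo-5-(methoxymethoxy)-3-methylbenzene
Product: 5 2-fluoro-3-iodo-6-(methoxymethoxy)-4-methylbenzaldehyde, via aryllithium 4 (not isolated)
Conditions: LiN(iPr)2 (LDA), THF, −78 °C; DMF, −78 → −40 °C; AcOH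
Reagents that add atoms: N,N-dimethylformamide, CN(C)C=O
Why: Directed ortho-metalation takes the most acidic ring hydrogen, flanked by fluorine and the MOM oxygen, with a lithium amide that does not exchange iodine at −78 °C, and the aryllithium is formylated by DMF.

Step 4
Reactants: 6 ethyl 4-(benzyloxy)-3-oxobutanoate
Product: 7 ethyl 4-(benzyloxy)-3-(trimethylsilyloxy)but-2-enoate (E/Z mixture)
Conditions: TMSCl, Et3N, hexane, rt
Reagents that add atoms: chlorotrimethylsilane, C[Si](C)(C)Cl
Why: O-silylation of the enol of the β-keto ester under amine base gives the conjugated silyl enol ether.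

Step 5
Reactants: 7 ethyl 4-(benzyloxy)-3-(trimethylsilyloxy)but-2-enoate
Product: 9 4-(benzyloxy)-1-ethoxy-1,3-bis(trimethylsilyloxy)buta-1,3-diene (isomer mixture), via lithium dienolate 8 (not isolated)
Conditions: LiN(iPr)2, THF, −78 °C; TMSCl, −78 °C → rt; used crude
Reagents that add atoms: chlorotrimethylsilane, C[Si](C)(C)Cl
Why: Kinetic γ-deprotonation of the vinylogous ester and O-silylation of the lithium dienolate give the electron-rich 1,3-bis(silyloxy)diene, which already carries the third ring B oxygen as a benzyl ether.

Step 6
Reactants: 10 3,3-diethoxyprop-1-yne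
Product: 12 methyl 4,4-diethoxybut-2-ynoate, via lithium acetylide 11 (not isolated)
Conditions: n-BuLi, THF, −78 °C; ClCO2Me, −78 → 0 °C
Reagents that add atoms: methyl chloroformate, COC(=O)Cl
Why: Deprotonation of the terminal alkyne and acylation of the lithium acetylide with the chloroformate give the ynoate.

Step 7
Reactants: 9 4-(benzyloxy)-1-ethoxy-1,3-bis(trimethylsilyloxy)buta-1,3-diene; 12 methyl 4,4-diethoxybut-2-ynoate
Product: 15 racemic 4-(benzyloxy)-5,7-dihydroxy-3-methoxy-2-benzofuran-1(3H)-one, via cyclohexadiene cycloadduct 13 (not isolated), via benzoate diethyl acetal 14 (not isolated)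
Conditions: toluene, 100 °C; then TsOH·H2O, MeOH, 60 °C
Reagents that add atoms: methanol, CO; water, O
Why: Diels–Alder benzannulation in which the nucleophilic diene terminus (the carbon with the benzyloxy group) bonds to the ynoate carbon β to the ester, 1,4-elimination of ethanol aromatises, and acidic methanol removes the silyl groups and closes the ortho acetal and ester to the methyl pseudo-ester, whose acetal carbon forms racemic and is left so.

Step 8
Reactants: 15 racemic 4-(benzyloxy)-5,7-dihydroxy-3-methoxy-2-benzofuran-1(3H)-one
Product: 16 4-(benzyloxy)-3-methoxy-5,7-bis(tetrahydro-2H-pyran-2-yloxy)-2-benzofuran-1(3H)-one (diastereomer mixture)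
Conditions: 3,4-dihydro-2H-pyran, PPTS, CH2Cl2, rt → 40 °C
Reagents that add atoms: 3,4-dihydro-2H-pyran, C1CCOC=C1
Why: Acid-catalysed addition of the two phenols to the enol ether gives THP acetals, which are stable to base and hydrogenolysis yet leave under much milder acid than the ring A MOM ether; their new acetal carbons are uncontrolled and are removed in step 11.

Step 9
Reactants: 16 4-(benzyloxy)-3-methoxy-5,7-bis(tetrahydro-2H-pyran-2-yloxy)-2-benzofuran-1(3H)-one
Product: 17 4-hydroxy-3-methoxy-5,7-bis(tetrahydro-2H-pyran-2-yloxy)-2-benzofuran-1(3H)-one
Conditions: H2 (1 atm), 10% Pd/C, EtOAc, rt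
Reagents that add atoms: none
Why: Hydrogenolysis of the aryl benzyl ether frees only the phenol that is to become the diaryl ether oxygen, the THP ethers and the lactone acetal being stable in neutral ethyl acetate.

Step 10
Reactants: 17 4-hydroxy-3-methoxy-5,7-bis(tetrahydro-2H-pyran-2-yloxy)-2-benzofuran-1(3H)-one; 5 2-fluoro-3-iodo-6-(methoxymethoxy)-4-methylbenzaldehyde
Product: 18 3-iodo-2-{[3-methoxy-1-oxo-5,7-bis(tetrahydro-2H-pyran-2-yloxy)-1,3-dihydro-2-benzofuran-4-yl]oxy}-6-(methoxymethoxy)-4-methylbenzaldehyde
Conditions: Cs2CO3, DMF, 80 °C
Reagents that add atoms: none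
Why: Nucleophilic aromatic substitution (addition–elimination) of the fluoride, activated by the ortho formyl group and the inductive pull of the ortho iodine, by the caesium phenoxide; the iodide is meta to the formyl group and is not displaced, and any pseudo-ester opened by base is reclosed in the acidic methanol of step 11.

Step 11
Reactants: 18 the bis-THP diaryl ether
Product: 19 2-[(5,7-dihydroxy-3-methoxy-1-oxo-1,3-dihydro-2-benzofuran-4-yl)oxy]-3-iodo-6-(methoxymethoxy)-4-methylbenzaldehyde (racemic methyl acetal)
Conditions: PPTS, MeOH, rt → 40 °C
Reagents that add atoms: none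
Why: Acid-catalysed transacetalisation to methanol removes the aryl THP ethers under conditions that leave the aryl MOM ether, the iodide and the methyl pseudo-ester intact.

Step 12
Reactants: 19 the ortho-iodo diaryl ether diol; 20 carbon monoxide
Product: 21 depsidone core, racemic methyl acetal (ring A with CH3, OMOM and CHO; ring D closed; ring B with one free hydroxyl and one free CH; ring C as 3-methoxyphthalide)
Conditions: CO (1 atm), Pd(OAc)2 (5 mol%), Xantphos (7.5 mol%), Et3N (3 equiv), toluene (0.02 M), 85 °C
Reagents that add atoms: none
Why: Pd(OAc)2 is reduced in situ to zerovalent palladium, which inserts into the ring A aryl–iodine bond; CO insertion gives an aroyl divalent palladium species, and the ring B phenoxide formed by triethylamine next to the ether oxygen attacks the acyl carbon (or binds palladium and undergoes C–O reductive elimination), so the aryl–carbonyl C–C bond and the acyl–oxygen bond are made in one operation. The closest known reaction type is the palladium-catalysed intramolecular aryloxycarbonylation (carbonylative lactonisation) of aryl iodides that carry a tethered phenol. Ring D closes in the 7-exo-trig mode at the acyl carbon, and the wide bite angle of Xantphos favours acyl formation and reductive elimination at atmospheric CO pressure. No stereocentre is formed and the racemic methyl acetal is untouched. The step needs chemoselectivity between the two free ring B hydroxyls and between cyclisation and intermolecular ester formation: the hydroxyl adjacent to the ether oxygen is the only one within reach of the aroyl palladium, the second one sits across the ring and is hydrogen-bonded to the phthalide carbonyl, and high dilution favours ring closure. Because the carbonyl carbon is built on the metal, the crowded site between the methyl group and the aryloxy oxygen never has to be acylated as an acid derivative, and the formyl group, the MOM ether and the acetal are inert to these conditions.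

Step 13
Reactants: 21 depsidone core
Product: 23 hydroxymethyl depsidone (21 with CH2OH on the ring B carbon between the free hydroxyl and the depsidone ester oxygen), via cyclic phenylboronate 22 (not isolated)
Conditions: PhB(OH)2, (CH2O)n, EtCO2H (cat.), toluene, reflux (Dean–Stark); then pinacol, THF, rt
Reagents that add atoms: paraformaldehyde (as formaldehyde), C=O
Why: Ortho-specific hydroxymethylation of a phenol through its phenylboronate, which delivers formaldehyde intramolecularly to the only free ortho carbon of the only free phenol and gives the cyclic boronate that pinacol cleaves; ring A cannot react because its oxygen is a MOM ether.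

Step 14
Reactants: 23 hydroxymethyl depsidone
Product: 24 racemic salazinic acid (free ring A phenol, CH2OH, hydroxyphthalide lactol)
Conditions: 2 M aq. HCl, THF, 45 °C
Reagents that add atoms: water, O
Why: Acid hydrolysis cleaves the MOM acetal and the methyl acetal of the pseudo-ester together and gives the freely epimerising racemic lactol, while the aryl ester of the depsidone is stable to aqueous acid.

Step 15
Reactants: 24 racemic salazinic acid; 25 fumaric acid
Product: 27 racemic target (racemic at the lactol carbon), via ortho-quinone methide 26 (not isolated)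
Conditions: fumaric acid (20 equiv), 1,4-dioxane, 4 Å molecular sieves, 95 °C; excess acid removed by washing with water
Reagents that add atoms: none
Why: Thermal, acid-assisted loss of water from the ortho-hydroxybenzyl alcohol gives an ortho-quinone methide that adds the carboxylic acid (conjugate addition that restores the aromatic ring), and the large excess of diacid with removal of water drives the equilibrium to the mono-ester, the (E) double bond being untouched.

Step 16
Reactants: 27 racemic target; 28 cinchonine or cinchonidine
Product: 29 cinchona alkaloid salt of the (R)-lactol acid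
Conditions: cinchonine or cinchonidine (1.0 equiv; chosen for the (R) lactol), MeCN/EtOAc, 45 °C, seeded slurry, slow cooling to 5 °C; filtration
Reagents that add atoms: none
Why: Proposed new method: the fumaric half-acid forms a salt with the quinuclidine nitrogen while the lactol carbon epimerises in solution through ring opening to the 2-formylbenzoate, a process the alkaloid base catalyses, so the two diastereomeric salts interconvert and the less soluble one, the (R)-lactol salt for the chosen alkaloid, crystallises and drains the equilibrium; the closest known reaction types are the crystallisation-induced diastereomer transformation of racemising acids as alkaloid salts and the base-mediated dynamic kinetic resolution of 3-hydroxyphthalides, and the (R) stereocentre is set by the lattice of the alkaloid salt.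

Step 17
Reactants: 29 alkaloid salt
Product: 30 CNP0379578.1, (R) at the lactol carbon
Conditions: 0.5 M aq. HCl, 0 °C (slurry); filtration, cold water wash, vacuum drying
Reagents that add atoms: none
Why: Protonation of the carboxylate in a cold aqueous slurry frees the sparingly soluble acid as a solid while the alkaloid hydrochloride dissolves, so the labile (R) lactol spends no time in basic solution and its configuration should be retained.

**Compound list**

1 | 3-fluoro-5-methylphenol | Cc1cc(O)cc(F)c1 | starting material
2 | 3-fluoro-4-iodo-5-methylphenol | Cc1cc(O)cc(F)c1I | intermediate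
3 | 1-fluoro-2-iodo-5-(methoxymethoxy)-3-methylbenzene | Cc1cc(OCOC)cc(F)c1I | intermediate
4 | [2-fluoro-3-iodo-6-(methoxymethoxy)-4-methylphenyl]lithium | Cc1cc(OCOC)c([Li])c(F)c1I | intermediate
5 | 2-fluoro-3-iodo-6-(methoxymethoxy)-4-methylbenzaldehyde | Cc1cc(OCOC)c(C=O)c(F)c1I | intermediate
6 | ethyl 4-(benzyloxy)-3-oxobutanoate | CCOC(=O)CC(=O)COCc1ccccc1 | starting material
7 | ethyl 4-(benzyloxy)-3-(trimethylsilyloxy)but-2-enoate (E/Z mixture) | CCOC(=O)C=C(COCc1ccccc1)O[Si](C)(C)C | intermediate
8 | lithium 4-(benzyloxy)-1-ethoxy-3-(trimethylsilyloxy)buta-1,3-dien-1-olate | CCOC(O[Li])=CC(O[Si](C)(C)C)=COCc1ccccc1 | intermediate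
9 | 4-(benzyloxy)-1-ethoxy-1,3-bis(trimethylsilyloxy)buta-1,3-diene (isomer mixture) | CCOC(O[Si](C)(C)C)=CC(O[Si](C)(C)C)=COCc1ccccc1 | intermediate
10 | 3,3-diethoxyprop-1-yne | C#CC(OCC)OCC | starting material
11 | (3,3-diethoxyprop-1-yn-1-yl)lithium | [Li]C#CC(OCC)OCC | intermediate
12 | methyl 4,4-diethoxybut-2-ynoate | CCOC(OCC)C#CC(=O)OC | intermediate
13 | methyl 3-(benzyloxy)-2-(diethoxymethyl)-6-ethoxy-4,6-bis(trimethylsilyloxy)cyclohexa-1,4-diene-1-carboxylate (isomer mixture) | CCOC1(O[Si](C)(C)C)C=C(O[Si](C)(C)C)C(OCc2ccccc2)C(C(OCC)OCC)=C1C(=O)OC | intermediate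
14 | methyl 3-(benzyloxy)-2-(diethoxymethyl)-4,6-dihydroxybenzoate | COC(=O)c1c(O)cc(O)c(OCc2ccccc2)c1C(OCC)OCC | intermediate
15 | racemic 4-(benzyloxy)-5,7-dihydroxy-3-methoxy-2-benzofuran-1(3H)-one | COC1OC(=O)c2c(O)cc(O)c(OCc3ccccc3)c12 | intermediate
16 | 4-(benzyloxy)-3-methoxy-5,7-bis(tetrahydro-2H-pyran-2-yloxy)-2-benzofuran-1(3H)-one (diastereomer mixture) | COC1OC(=O)c2c(OC3CCCCO3)cc(OC3CCCCO3)c(OCc3ccccc3)c12 | intermediate
17 | 4-hydroxy-3-methoxy-5,7-bis(tetrahydro-2H-pyran-2-yloxy)-2-benzofuran-1(3H)-one (diastereomer mixture) | COC1OC(=O)c2c(OC3CCCCO3)cc(OC3CCCCO3)c(O)c12 | intermediate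
18 | 3-iodo-2-{[3-methoxy-1-oxo-5,7-bis(tetrahydro-2H-pyran-2-yloxy)-1,3-dihydro-2-benzofuran-4-yl]oxy}-6-(methoxymethoxy)-4-methylbenzaldehyde (diastereomer mixture) | Cc1cc(OCOC)c(C=O)c(Oc2c(OC3CCCCO3)cc(OC3CCCCO3)c3c2C(OC)OC3=O)c1I | intermediate
19 | 2-[(5,7-dihydroxy-3-methoxy-1-oxo-1,3-dihydro-2-benzofuran-4-yl)oxy]-3-iodo-6-(methoxymethoxy)-4-methylbenzaldehyde (racemic) | Cc1cc(OCOC)c(C=O)c(Oc2c(O)cc(O)c3c2C(OC)OC3=O)c1I | intermediate
20 | carbon monoxide | [C-]#[O+] | starting material
21 | depsidone core, racemic methyl acetal (ring A: CH3, OMOM, CHO; ring B: one free OH, one free CH) | Cc1cc(OCOC)c(C=O)c2c1C(=O)Oc1cc(O)c3c(c1O2)C(OC)OC3=O | intermediate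
22 | cyclic phenylboronate of 23 (ring B O–B(Ph)–O–CH2 six-membered ring, racemic) | Cc1cc(OCOC)c(C=O)c2c1C(=O)Oc1c3COB(c4ccccc4)Oc3c3c(c1O2)C(OC)OC3=O | intermediate
23 | hydroxymethyl depsidone, MOM ether and methyl acetal retained (racemic) | Cc1cc(OCOC)c(C=O)c2c1C(=O)Oc1c(CO)c(O)c3c(c1O2)C(OC)OC3=O | intermediate
24 | racemic salazinic acid | Cc1cc(O)c(C=O)c2c1C(=O)Oc1c(CO)c(O)c3c(c1O2)C(O)OC3=O | intermediate
25 | fumaric acid | OC(=O)/C=C/C(=O)O | starting material
26 | ortho-quinone methide of 24 (ring B ketone with exocyclic CH2, racemic) | Cc1cc(O)c(C=O)c2c1C(=O)OC1=C(O2)C3=C(C(=O)OC3O)C(=O)C1=C | intermediate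
27 | racemic target (fumarate half-ester, racemic lactol) | Cc1cc(O)c(C=O)c2c1C(=O)Oc1c(COC(=O)/C=C/C(=O)O)c(O)c3c(c1O2)C(O)OC3=O | intermediate
28 | cinchonine or cinchonidine (alkaloid stereochemistry not shown here or in 29) | c1ccc2c(c1)c(ccn2)C(C3CC4CCN3CC4C=C)O | starting material
29 | cinchona alkaloid salt of the (R)-lactol acid | Cc1cc(O)c(C=O)c2c1C(=O)Oc1c(COC(=O)/C=C/C(=O)[O-])c(O)c3c(c1O2)[C@H](O)OC3=O.c1ccc2c(c1)c(ccn2)C(C3CC4CC[NH+]3CC4C=C)O | intermediate
30 | CNP0379578.1, (R) lactol | Cc1cc(O)c(C=O)c2c1C(=O)Oc1c(COC(=O)/C=C/C(=O)O)c(O)c3c(c1O2)[C@H](O)OC3=O | target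

**Step count**

Total: 17 steps. Longest linear sequence: 13 steps (6 to 30 through steps 4, 5 and 7 to 17).

**Steps most likely to fail**

Step 16 (Proposed new method). No salt may crystallise with useful diastereomeric preference, epimerisation in the mother liquor may be slower than crystallisation of both salts, or the lactol may racemise while the acid is liberated. The fallback uses known practice and sets out from 27. The enantiomers are separated by preparative chromatography on an immobilised amylose tris(3,5-dimethylphenylcarbamate) phase with CO2/MeCN containing 0.1% formic acid at 10 °C. The unwanted enantiomer is racemised with a trace of Et3N in MeCN and recycled. The route is rejoined at 30, and this fallback makes no new compound (F0).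

Step 12. The aroyl palladium may be captured too slowly by the hindered, hydrogen-bonded phenoxide, so that hydrodeiodination or intermolecular ester formation takes over. The fallback sets out from 19 and separates C–C bond formation from ring closure. Aryloxycarbonylation of 19 with 2,4,6-trichlorophenyl formate as a solid CO source (Pd(OAc)2, Xantphos, Et3N, toluene, 80 °C) should give 2,4,6-trichlorophenyl 2-[(5,7-dihydroxy-3-methoxy-1-oxo-1,3-dihydro-2-benzofuran-4-yl)oxy]-3-formyl-4-(methoxymethoxy)-6-methylbenzoate F1. This activated ester is then closed by intramolecular transesterification (DMAP, Et3N, MeCN, high dilution, 60 °C), which returns the route to 21.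

Step 13. The hydrogen-bonded, acyloxy-flanked ring B phenol may be too poor a nucleophile toward boron-bound formaldehyde, or the MOM ether may be lost on heating with acid so that ring A is hydroxymethylated as well. The fallback sets out from 21. Bromination ortho to the free phenol (NBS, MeCN, 0 °C) should give the ring B bromide of 21 F2. Stille coupling of this bromide with Bu3SnCH2OH (Pd(PPh3)4, 1,4-dioxane, 90 °C) installs the hydroxymethyl group and returns the route to 23.

**Further compounds**

F0 | step 16 | none | none
F1 | step 12 | 2,4,6-trichlorophenyl 2-[(5,7-dihydroxy-3-methoxy-1-oxo-1,3-dihydro-2-benzofuran-4-yl)oxy]-3-formyl-4-(methoxymethoxy)-6-methylbenzoate (racemic) | Cc1cc(OCOC)c(C=O)c(Oc2c(O)cc(O)c3c2C(OC)OC3=O)c1C(=O)Oc1c(Cl)cc(Cl)cc1Cl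
F2 | step 13 | ring B bromide of 21 (Br on the carbon between the free hydroxyl and the depsidone ester oxygen, racemic) | Cc1cc(OCOC)c(C=O)c2c1C(=O)Oc1c(Br)c(O)c3c(c1O2)C(OC)OC3=O
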